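## Structural features

The target is an unbranched C15 chain (C1 the alkyne terminus, C15 the ethyl terminus) in which an oxygen atom bridges C6 and C12, so that C7 to C11 complete a single oxocane, ring A. C6 carries the (Z)-pent-2-en-4-ynyl arm (C1–C5) and C12 carries the 1-acetoxypropyl arm (C13–C15); the two arms are cis across the ring oxygen (6R, 12R). The six stereocentres form three adjacent pairs: C6/C7 (the C7 acetate on the same ring face as the C5 arm), C9/C10 (a cis-diol on the opposite face) and C12/C13 (ring oxygen and O13 anti in the extended chain, 13S). The fragile groups are the terminal Z-enyne, which rules out hydrogenation, dissolving metals and strong base late in the route, and the two secondary acetates next to two free hydroxyls, which limit the last operations to fluoride and mild aqueous acid. The real difficulty is the medium ring: closing an eight-membered ether by C–O or C–C bond formation costs entropy and transannular strain, and five of the six stereocentres sit on that ring. The feature exploited is that removing the ring oxygen and bonding C6 to C12 gives a seven-membered carbocycle in which C6 is a carbonyl carbon on a mirror plane bisecting the C9–C10 bond, so the cis-dioxygenated cycloheptanone is meso. The oxocane can therefore come from oxygen insertion into the C6–C12 bond of a desymmetrised cycloheptanone, a ring enlargement instead of a ring closure.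

## Logic of the disconnections

**26 to 25.** The two C–O bonds from O9 and O10 to an isopropylidene carbon are restored. This keeps the C9/C10 hydroxyls apart from the two that must be acetylated, so no regioselective acylation is needed. The forward hydrolysis must spare two acetates and the enyne, hence aqueous acetic acid.

**25 to 24 to 23.** The two acetyl C–O bonds are cut, and silicon is put back on O7 and on C1. Both acetates can then go on in one operation, and one fluoride treatment frees O7 and the alkyne together. The fluoride step must leave the acetonide alone.

**23 to 21 and 22.** The C13–C14 bond is cut. C13 then derives from the oxygenated one-carbon arm present since the alkylation, and its configuration is set late by addition to an aldehyde. The forward step must give the anti (non-chelation) isomer, which a chelating ethylmagnesium reagent would not secure; a catalyst-controlled addition of 22 is therefore required.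

**21 to 20 to 19.** The C13 oxidation level is adjusted and silicon is returned to O13. The simplification is that O7 and O13 carry the same protecting group. The demand is that the primary silyl ether be released in the presence of the hindered secondary one.

**19 to 14 and 17; 17 to 15 and 16.** The sp2–sp3 bond C4–C5 and the C6–H bond are cut. The whole enyne arm then arrives in one operation with its Z geometry preformed, and C6 is set in the same operation by addition to an exocyclic enol ether. The borane must approach the face opposite the O7 silyl ether and the C12 arm, and the coupling must retain the alkene geometry. For 17 the C2–C3 bond is cut; the Z geometry is bought with 15.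

**14 to 13.** The C5=C6 bond is replaced by the lactone carbonyl. This returns the route to a lactone, the product type of the key step. The methylenation must be non-acidic and tolerate silyl ethers and the acetal.

**13 to 12 to 11.** The silyl ethers are removed and benzyl is put back on O13. Benzyl is what the alkylating agent delivers and it survives peracid and enolate chemistry, but it can only be removed by hydrogenolysis while the molecule has no C=C or C≡C bond, that is, at the lactone stage. The hydroxy lactone must be handled under neutral conditions so that it does not translactonise.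

**11 to 9.** The C7–O bond is cut. C7 is the α-carbon of the lactone, the one position where oxygen can enter through an enolate. The oxidant must attack the face that carries the C12 arm, away from the acetonide.

**9 to 7.** The C6–O and O–C12 bonds are removed and the C6–C12 bond is restored. The eight-membered ether becomes a seven-membered ketone with three stereocentres, two of them a meso pair. The forward step must make C12, not C7, migrate, with retention, and the acetonide must survive the peracid.

**7 to 4 and 5.** The C12–C13 bond is cut, leaving a symmetric ketone. The forward alkylation must distinguish the two enantiotopic α-methylene groups and put the new arm trans to the acetonide.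

**4 to 2 and 3; 2 to 1.** The acetal C–O bonds and then the two C–O bonds of the diol are cut, back to a symmetric cycloalkenone. The only demand is syn addition to the ring alkene.

## Other disconnections considered

**Alternative 1: ring-closing aldol at C8–C9.** The cut opens ring A to an acyclic di-secondary ether A2 with a C7 enol silane at one end and a C9 aldehyde at the other. In the forward step BF3·OEt2 would activate the aldehyde and the enol silane terminus C8 would close the ring to the β-hydroxy ketone A1.
- In favour: the ether oxygen, C6, C10, C12 and C13 are fixed in an open chain by acyclic methods that do not depend on medium-ring conformations. The allyl group of A1 is a ready handle for the enyne. The new C9 carbinol should follow Felkin–Anh induction from the C10 silyloxy group, which corresponds to the cis-diol. The C7 ketone is placed for a C9-hydroxyl-directed 1,3-anti reduction, the C7/C9 relationship of the target.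
- Against: the ring is closed by C–C bond formation at eight-membered size, so intermolecular aldol and retro-aldol pathways compete and high dilution is needed. The methyl ketone must be enolised away from the acidic, epimerisable C6–H. After reduction O7 and O9 must be told apart, since only O7 is acetylated. A2 needs a long linear preparation.
- Comparison: on control of C6 and on having C13 in place from the start, Alternative 1 is the better. On the ring-forming event the chosen plan is better, because 9 arises by a 1,2-shift inside an existing ring. Step economy favours the chosen plan, which starts from a meso ring and needs no hydroxyl differentiation at C7/C9.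

**Alternative 2: late oxiranium ring expansion.** The O–C6 and C7–OAc bonds are cut together and the ring oxygen is reconnected to C7, giving the cis-2,7-disubstituted oxepane A4 with a chloromethanesulfonate on the exocyclic C6. In the forward step the ring oxygen would displace the sulfonate with inversion, and acetate from Zn(OAc)2 would open the oxiranium ion at C7 with inversion, giving A3, which is the same compound as 25.
- In favour: the step is stereospecific at both C6 and C7, needs no protecting group on O7, starts from a seven-membered ether that is easier to make than an eight-membered one, and its product is one hydrolysis from the target.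
- Against: the oxiranium ion can also be opened at C6, which returns an oxepane, and the seven-to-eight enlargement has less driving force than smaller homologues. The enyne, the C13 acetate and the acetonide must all tolerate warm acetic acid with a zinc salt. A4 itself, with five stereocentres and the enyne, must be built first, so the difficulty is shifted to the oxepane.
- Comparison: on C6/C7 stereocontrol and on the end game Alternative 2 is the better. On access to the ring and on regiochemical reliability the chosen plan is at least its equal. Overall step count should be comparable.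

**Alternative 3: ketene acetal Claisen ring expansion.** The C7–C8 bond is cut and the lactone A5 is traced to the 2-methylene-4-vinyl-1,3-dioxane A6 (drawn as its 4,6-cis isomer). In the forward step A6, made in situ by selenoxide elimination, would rearrange to A5, forming C7–C8 and breaking O–C10.
- In favour: this is also a ring enlargement (six to eight) that avoids medium-ring closure, and the reaction type is well established for this ring size. C12 and C13 with the ethyl group come from an acyclic 1,3-diol, so no late ethyl addition and no benzyl-to-silyl exchange is needed. A5 is the same kind of lactone as 9, so the same C7 and C6 chemistry would follow.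
- Against: the C9/C10 diol must be added later by dihydroxylation of the ring alkene on the face opposite the C12 arm, and that selectivity cannot be taken for granted in a flexible oxocene. The acyclic diol and its selenoacetal cost several steps.
- Comparison: on C13 Alternative 3 is the better. On the C9/C10 diol the chosen plan is the better, since the diol is present from step 1 with no facial question. As ring-forming mechanisms the two are equal, both being concerted rearrangements of defined stereochemical course. Step economy is roughly equal.

Key step: step 4

Remark: locants C1–C15 and the descriptors attached to them refer throughout to the carbon chain of the target.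
Remark: compounds 7 and 9 were compared atom by atom with 26; both have the required 9R,10S,12R configuration (C12 retained in the migration), so no structure needed correction.
Assumption: the route is written for the lithium bis(1-phenylethyl)amide enantiomer that removes the α-proton of 4 leading to 6.

## Route

Step 1
Reactants: 1 cyclohept-4-en-1-one
Product: 2 cis-4,5-dihydroxycycloheptan-1-one (meso; 4R,5S)
Conditions: OsO4 (cat.), N-methylmorpholine N-oxide, acetone/H2O, rt
Reagents that add atoms: OsO4 O=[Os](=O)(=O)=O; N-methylmorpholine N-oxide C[N+]1([O-])CCOCC1; water O
Why: Catalytic syn-dihydroxylation; suprafacial addition of OsO4 to the cis ring alkene can only give the cis (meso) diol, and the ketone is inert; partial transannular hemiketal formation does not matter because step 2 drains the open diol.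

Step 2
Reactants: 2 cis-4,5-dihydroxycycloheptan-1-one; 3 2,2-dimethoxypropane
Product: 4 cis-4,5-(isopropylidenedioxy)cycloheptan-1-one (meso acetonide)
Conditions: p-TsOH·H2O (cat.), acetone, rt; then Et3N
Reagents that add atoms: none
Why: Acid-catalysed transketalisation; the cis-1,2-diol closes the dioxolane, and the product keeps the mirror plane through the carbonyl, so the C7 and C12 methylene groups are enantiotopic.

Step 3
Reactants: 4 cis-4,5-(isopropylidenedioxy)cycloheptan-1-one; 5 benzyl chloromethyl ether
Product: 7 (2R,4S,5R)-2-[(benzyloxy)methyl]-4,5-(isopropylidenedioxy)cycloheptan-1-one, via lithium enolate 6 (not isolated)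
Conditions: C2-symmetric bis(1-phenylethyl)amine·HCl (enantiomer chosen for (9R,10S)-6), n-BuLi (2 equiv), THF, −78 °C; 4; then 5, −78 → −40 °C; aq. NH4Cl
Reagents that add atoms: none
Why: Enantioselective deprotonation of a meso ketone by a homochiral lithium amide (LiCl formed in situ sharpens the selection) fixes the absolute sense of C9/C10, and the enolate is C-alkylated (SN2) by the reactive α-chloro ether. The electrophile should approach C12 on the face away from the cis-fused dioxolane, placing CH2OBn trans to the acetonide oxygens (12R); low temperature and a cold quench keep the centre from equilibrating.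

Step 4
Reactants: 7 (2R,4S,5R)-2-[(benzyloxy)methyl]-4,5-(isopropylidenedioxy)cycloheptan-1-one
Product: 9 (5R,6S,8R)-8-[(benzyloxy)methyl]-5,6-(isopropylidenedioxy)oxocan-2-one, via Criegee adduct 8 (not isolated)
Conditions: CF3CO3H [from (CF3CO)2O and urea·H2O2], Na2HPO4, CH2Cl2, 0 °C → rt
Reagents that add atoms: trifluoroperacetic acid OOC(=O)C(F)(F)F
Why: The peracid adds to the C6 carbonyl to give the tetrahedral Criegee adduct 8. In 8 the C6–C12 bond antiperiplanar to the O–O bond shifts to oxygen as trifluoroacetate leaves, forming O–C12 beside the new C6–O bond and turning the cycloheptanone into the oxocan-2-one. The closest known reaction type is the Baeyer–Villiger ring expansion of 2-alkylcycloalkanones, cycloheptanones included, to the lactone of the more substituted α-carbon. The eight-membered ring is not closed by a cyclisation: it arises by a 1,2-shift within an existing ring (seven to eight), so neither dilution nor a favourable end-to-end conformation is needed. No stereocentre is created; C12 migrates with retention, so the 12R centre of 7 becomes the ether carbon of 9, and C9/C10 are untouched. The selectivity needed is regiochemical, C12 against C7: the secondary C12 carries positive charge in the transition state better than the primary C7, and the benzyloxy oxygen is one carbon removed, so its inductive retardation should be small. Chemoselectivity is secured by the substrate: there is no alkene to epoxidise, the benzyl ether is inert, and Na2HPO4 keeps the acidity below what the acetonide tolerates.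

Step 5
Reactants: 9 (5R,6S,8R)-8-[(benzyloxy)methyl]-5,6-(isopropylidenedioxy)oxocan-2-one
Product: 11 (3R,5R,6S,8R)-8-[(benzyloxy)methyl]-3-hydroxy-5,6-(isopropylidenedioxy)oxocan-2-one, via potassium enolate 10 (not isolated)
Conditions: KN(SiMe3)2, THF, −78 °C; 2-(phenylsulfonyl)-3-phenyloxaziridine, −78 °C; aq. NH4Cl
Reagents that add atoms: 2-(phenylsulfonyl)-3-phenyloxaziridine O=S(=O)(c1ccccc1)N1OC1c1ccccc1
Why: Enolate oxidation by an N-sulfonyloxaziridine; the potassium enolate avoids addition to the sulfonimine by-product. The dioxolane at C9/C10 (C9 is β to C7) screens one face of the enolate, so oxygen should enter on the face of the C12 arm and give 7R.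

Step 6
Reactants: 11 (3R,5R,6S,8R)-8-[(benzyloxy)methyl]-3-hydroxy-5,6-(isopropylidenedioxy)oxocan-2-one
Product: 12 (3R,5R,6S,8R)-3-hydroxy-8-(hydroxymethyl)-5,6-(isopropylidenedioxy)oxocan-2-one
Conditions: H2 (1 atm), 10% Pd/C, EtOAc, rt
Reagents that add atoms: none
Why: Hydrogenolysis of the benzyl ether, placed here because it is the last point at which the molecule has no C=C or C≡C bond; lactone and acetonide are inert, and the neutral medium gives no reason for acyl migration to O13.

Step 7
Reactants: 12 (3R,5R,6S,8R)-3-hydroxy-8-(hydroxymethyl)-5,6-(isopropylidenedioxy)oxocan-2-one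
Product: 13 (3R,5R,6S,8R)-3-(tert-butyldimethylsilyloxy)-8-[(tert-butyldimethylsilyloxy)methyl]-5,6-(isopropylidenedioxy)oxocan-2-one
Conditions: TBSOTf (2.5 equiv), 2,6-lutidine, CH2Cl2, −78 → 0 °C
Reagents that add atoms: tert-butyldimethylsilyl trifluoromethanesulfonate CC(C)(C)[Si](C)(C)OS(=O)(=O)C(F)(F)F
Why: Silylation of both hydroxyls with a silyl triflate and a hindered base; the bulky O7 silyl ether later directs the hydroboration, and the primary O13 silyl ether can be released selectively.

Step 8
Reactants: 13 (3R,5R,6S,8R)-3-(tert-butyldimethylsilyloxy)-8-[(tert-butyldimethylsilyloxy)methyl]-5,6-(isopropylidenedioxy)oxocan-2-one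
Product: 14 (3R,5R,6S,8R)-3-(tert-butyldimethylsilyloxy)-8-[(tert-butyldimethylsilyloxy)methyl]-5,6-(isopropylidenedioxy)-2-methyleneoxocane
Conditions: Cp2TiMe2, toluene, 70 °C, dark; filtration through basic alumina
Reagents that add atoms: Cp2TiMe2 [CH3-].[CH3-].[Ti+4].c1cc[cH-]c1.c1cc[cH-]c1
Why: Petasis methylenation of the lactone carbonyl through thermally generated Cp2Ti=CH2; it is non-acidic, tolerates silyl ethers and the acetal, touches no stereocentre, and supplies C5 as the exocyclic enol ether.

Step 9
Reactants: 15 cis-1,2-dichloroethene; 16 (triisopropylsilyl)acetylene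
Product: 17 (Z)-1-chloro-4-(triisopropylsilyl)but-1-en-3-yne
Conditions: Pd(PPh3)4 (cat.), CuI (cat.), n-BuNH2, Et2O, rt (15 in excess)
Reagents that add atoms: none
Why: Sonogashira coupling; excess dihalide enforces mono-coupling, and oxidative addition and reductive elimination retain the Z geometry bought with 15.

Step 10
Reactants: 14 (3R,5R,6S,8R)-3-(tert-butyldimethylsilyloxy)-8-[(tert-butyldimethylsilyloxy)methyl]-5,6-(isopropylidenedioxy)-2-methyleneoxocane; 17 (Z)-1-chloro-4-(triisopropylsilyl)but-1-en-3-yne
Product: 19 oxocane with C6 (Z)-5-(triisopropylsilyl)pent-2-en-4-ynyl arm; C7 OTBS; C9/C10 acetonide; C12 CH2OTBS (6R,7R,9R,10S,12R), via B-alkyl-9-BBN 18 (not isolated)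
Conditions: 9-BBN, THF, 0 °C → rt; then 3 M aq. K3PO4, 17, Pd(OAc)2 (cat.), SPhos (cat.), THF, 45 °C
Reagents that add atoms: none
Why: Anti-Markovnikov hydroboration of the exocyclic enol ether puts boron on C5, and B-alkyl Suzuki–Miyaura coupling with the alkenyl chloride then forms C4–C5 with retention of the Z geometry. C6 is set in the hydroboration: allylic strain with the exocyclic methylene should turn the C7 silyloxy group out of the alkene plane, so the borane approaches anti to it and anti to the C12 arm, and C5 ends up cis to O7 and to C13 (6R).

Step 11
Reactants: 19 oxocane with C6 silylated enyne arm; C7 OTBS; C12 CH2OTBS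
Product: 20 primary alcohol: as 19 but C12 CH2OH (6R,7R,9R,10S,12R)
Conditions: HF·pyridine, pyridine, THF, 0 °C
Reagents that add atoms: none
Why: Selective desilylation; the unhindered primary silyl ether is cleaved by buffered HF·pyridine well before the secondary C7 silyl ether flanked by two ring substituents, and the alkynylsilane and acetonide are inert.

Step 12
Reactants: 20 primary alcohol (C13 OH)
Product: 21 aldehyde: as 20 but C13 is CHO (6R,7R,9R,10S,12R)
Conditions: Dess–Martin periodinane, pyridine, CH2Cl2, 0 °C → rt
Reagents that add atoms: none
Why: Dess–Martin oxidation under buffered, non-enolising conditions, so the α-alkoxy centre C12 should not epimerise; the aldehyde is used at once.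

Step 13
Reactants: 21 C13 aldehyde; 22 diethylzinc
Product: 23 secondary alcohol: as 21 but C13 is (S)-CH(OH)CH2CH3 (6R,7R,9R,10S,12R,13S)
Conditions: Ti(OiPr)4, (1R,2R)-N,N'-bis(trifluoromethanesulfonyl)cyclohexane-1,2-diamine (cat.), toluene, −20 °C; aq. NH4Cl
Reagents that add atoms: none
Why: Catalytic enantioselective addition of a dialkylzinc through a chiral titanium bis(sulfonamide) complex. The (R,R)-ligand is expected to deliver ethyl to the Si face of the aldehyde, which is also the Felkin–Anh face of this α-alkoxy aldehyde under the non-chelating titanium-rich conditions, so reagent and substrate should reinforce each other for 13S.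

Step 14
Reactants: 23 secondary alcohol (13S) with C7 OTBS and alkynyl triisopropylsilyl group
Product: 24 diol: C7 OH and C13 OH; terminal (Z)-enyne; C9/C10 acetonide (6R,7R,9R,10S,12R,13S)
Conditions: Bu4NF, THF, 0 °C → rt
Reagents that add atoms: none
Why: Fluoride cleaves the O–Si bond at O7 and the C(sp)–Si bond in one operation; the acetonide is untouched and no ester is yet present.

Step 15
Reactants: 24 diol with terminal (Z)-enyne and C9/C10 acetonide
Product: 25 diacetate: C7 OAc and C13 OAc; C9/C10 acetonide (6R,7R,9R,10S,12R,13S)
Conditions: Ac2O, pyridine, DMAP (cat.), CH2Cl2, rt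
Reagents that add atoms: acetic anhydride CC(=O)OC(C)=O
Why: DMAP-catalysed acylation of the only two free hydroxyls; no regiochemical question arises because O9 and O10 are still tied up in the acetonide.

Step 16
Reactants: 25 diacetate acetonide
Product: 26 target: (6R,7R,9R,10S,12R,13S)-7,13-diacetoxy-6,12-epoxypentadec-3(Z)-en-1-yne-9,10-diol
Conditions: AcOH/H2O (4:1), 50 °C
Reagents that add atoms: none
Why: Acid-catalysed acetal hydrolysis; secondary acetates and the Z-enyne are stable in aqueous acetic acid, and acyl migration to the freed hydroxyls is slow under acid.

## Compound list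

1 | cyclohept-4-en-1-one | O=C1CCC=CCC1 | starting material
2 | cis-4,5-dihydroxycycloheptan-1-one (meso; 4R,5S) | O=C1CC[C@@H](O)[C@@H](O)CC1 | intermediate
3 | 2,2-dimethoxypropane | COC(C)(C)OC | starting material
4 | cis-4,5-(isopropylidenedioxy)cycloheptan-1-one (meso acetonide) | O=C1CC[C@H]2OC(C)(C)O[C@H]2CC1 | intermediate
5 | benzyl chloromethyl ether | ClCOCc1ccccc1 | starting material
6 | lithium enolate of 4 (C6=C12 enolate; 9R,10S) | [Li]OC1=CC[C@@H]2OC(C)(C)O[C@@H]2CC1 | intermediate (not isolated)
7 | (2R,4S,5R)-2-[(benzyloxy)methyl]-4,5-(isopropylidenedioxy)cycloheptan-1-one (9R,10S,12R; CH2OBn trans to the acetonide oxygens) | O=C1CC[C@H]2OC(C)(C)O[C@H]2C[C@@H]1COCc1ccccc1 | intermediate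
8 | Criegee adduct of 7: C6 carries OH and OOC(O)CF3 (C6 configuration undefined) | OC1(OOC(=O)C(F)(F)F)CC[C@H]2OC(C)(C)O[C@H]2C[C@@H]1COCc1ccccc1 | intermediate (not isolated)
9 | (5R,6S,8R)-8-[(benzyloxy)methyl]-5,6-(isopropylidenedioxy)oxocan-2-one | O=C1CC[C@H]2OC(C)(C)O[C@H]2C[C@H](COCc3ccccc3)O1 | intermediate
10 | potassium enolate of 9 (C6=C7) | [K]O/C1=C/C[C@H]2OC(C)(C)O[C@H]2C[C@H](COCc3ccccc3)O1 | intermediate (not isolated)
11 | (3R,5R,6S,8R)-8-[(benzyloxy)methyl]-3-hydroxy-5,6-(isopropylidenedioxy)oxocan-2-one (7R) | O=C1[C@H](O)C[C@H]2OC(C)(C)O[C@H]2C[C@H](COCc3ccccc3)O1 | intermediate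
12 | (3R,5R,6S,8R)-3-hydroxy-8-(hydroxymethyl)-5,6-(isopropylidenedioxy)oxocan-2-one | O=C1[C@H](O)C[C@H]2OC(C)(C)O[C@H]2C[C@H](CO)O1 | intermediate
13 | (3R,5R,6S,8R)-3-(tert-butyldimethylsilyloxy)-8-[(tert-butyldimethylsilyloxy)methyl]-5,6-(isopropylidenedioxy)oxocan-2-one | O=C1[C@H](O[Si](C)(C)C(C)(C)C)C[C@H]2OC(C)(C)O[C@H]2C[C@H](CO[Si](C)(C)C(C)(C)C)O1 | intermediate
14 | (3R,5R,6S,8R)-3-(tert-butyldimethylsilyloxy)-8-[(tert-butyldimethylsilyloxy)methyl]-5,6-(isopropylidenedioxy)-2-methyleneoxocane | C=C1[C@H](O[Si](C)(C)C(C)(C)C)C[C@H]2OC(C)(C)O[C@H]2C[C@H](CO[Si](C)(C)C(C)(C)C)O1 | intermediate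
15 | cis-1,2-dichloroethene | Cl/C=C\Cl | starting material
16 | (triisopropylsilyl)acetylene | C#C[Si](C(C)C)(C(C)C)C(C)C | starting material
17 | (Z)-1-chloro-4-(triisopropylsilyl)but-1-en-3-yne | Cl/C=C\C#C[Si](C(C)C)(C(C)C)C(C)C | intermediate
18 | B-alkyl-9-BBN: 9-borabicyclo[3.3.1]nonan-9-yl on C5; C6 H set (6R,7R,9R,10S,12R) | C(B1C2CCCC1CCC2)[C@H]3O[C@@H](CO[Si](C)(C)C(C)(C)C)C[C@@H]4OC(C)(C)O[C@@H]4C[C@H]3O[Si](C)(C)C(C)(C)C | intermediate (not isolated)
19 | oxocane with C6 (Z)-5-(triisopropylsilyl)pent-2-en-4-ynyl arm, C7 OTBS, C9/C10 acetonide, C12 CH2OTBS (6R,7R,9R,10S,12R) | CC(C)[Si](C(C)C)(C(C)C)C#C/C=C\C[C@H]1O[C@@H](CO[Si](C)(C)C(C)(C)C)C[C@@H]2OC(C)(C)O[C@@H]2C[C@H]1O[Si](C)(C)C(C)(C)C | intermediate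
20 | primary alcohol: as 19 with C12 CH2OH | CC(C)[Si](C(C)C)(C(C)C)C#C/C=C\C[C@H]1O[C@@H](CO)C[C@@H]2OC(C)(C)O[C@@H]2C[C@H]1O[Si](C)(C)C(C)(C)C | intermediate
21 | aldehyde: as 20 with C13 CHO | CC(C)[Si](C(C)C)(C(C)C)C#C/C=C\C[C@H]1O[C@@H](C=O)C[C@@H]2OC(C)(C)O[C@@H]2C[C@H]1O[Si](C)(C)C(C)(C)C | intermediate
22 | diethylzinc | CC[Zn]CC | starting material
23 | secondary alcohol: as 21 with C13 (S)-CH(OH)CH2CH3 (6R,7R,9R,10S,12R,13S) | CC(C)[Si](C(C)C)(C(C)C)C#C/C=C\C[C@H]1O[C@@H]([C@H](CC)O)C[C@@H]2OC(C)(C)O[C@@H]2C[C@H]1O[Si](C)(C)C(C)(C)C | intermediate
24 | diol: C7 OH, C13 OH, terminal (Z)-enyne, C9/C10 acetonide | C#C/C=C\C[C@H]1O[C@@H]([C@H](CC)O)C[C@@H]2OC(C)(C)O[C@@H]2C[C@H]1O | intermediate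
25 | diacetate: C7 OAc, C13 OAc, C9/C10 acetonide | C#C/C=C\C[C@H]1O[C@@H]([C@H](CC)OC(C)=O)C[C@@H]2OC(C)(C)O[C@@H]2C[C@H]1OC(C)=O | intermediate
26 | target, (6R,7R,9R,10S,12R,13S)-7,13-diacetoxy-6,12-epoxypentadec-3(Z)-en-1-yne-9,10-diol | C#C/C=C\C[C@H]1O[C@@H]([C@H](CC)OC(C)=O)C[C@H](O)[C@H](O)C[C@H]1OC(C)=O | target

## Step count and least certain steps

Total: 16 steps. Longest linear sequence: 15 steps (steps 1–8 and 10–16, from 1); step 9 is a one-step side branch.

**Step 4 (key step).** The primary C7 may migrate in competition, because the inductive pull of the benzyloxy group lowers the migratory aptitude of C12; the trifluoroacetic acid formed may also cleave the acetonide if buffering is insufficient. Fallback: oxygen insertion by a Baeyer–Villiger monooxygenase of the cyclohexanone monooxygenase type (O2, NADPH recycled with glucose and glucose dehydrogenase, aqueous buffer near pH 8), directly from 7 to 9. Regiochemistry is then set by the enzyme pocket and not by migratory aptitude, and the neutral medium spares the acetal; no new compound is made (F0).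

**Step 3.** The chiral amide may discriminate the enantiotopic α-protons poorly, proton exchange between enolate and product may erode the enantiomeric purity and cause dialkylation, and approach of the electrophile syn to the dioxolane would give the cis isomer. Fallback from 4: the same amide with Me3SiCl present during deprotonation (internal quench, THF, −100 → −78 °C) should give the trimethylsilyl enol ether F1, which can be isolated and assayed. F1 is then alkylated with 5 under TiCl4 in CH2Cl2 at −78 °C, an SN1-type reaction of the benzyloxymethyl cation with the enol silane in which no basic enolate is present, and the route is rejoined at 7.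

**Step 5.** Oxygen transfer may occur on the wrong face of the enolate, and the lactone enolate may fragment if allowed to warm. A single enantiomer of a camphor-derived sulfonyloxaziridine may be tried first as a reagent-control variant. Fallback from 9: the hydroxylation is run as before and the 7-epimeric alcohol F2 is accepted. F2 is inverted by Mitsunobu reaction with chloroacetic acid (PPh3, diisopropyl azodicarboxylate, THF, 0 °C), SN2 at the activated α-carbon, to give the (7R)-chloroacetate F3. The chloroacetyl group is removed with thiourea and NaHCO3 in EtOH without opening the lactone, and the route is rejoined at 11.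

**Step 10.** The borane may add to the other face of the enol ether and give the C6 epimer, the exocyclic enol ether may isomerise into the ring before it is hydroborated, and oxidative addition of the alkenyl chloride may be slow.

**Step 13.** Chelation of zinc or titanium between the ring oxygen and the aldehyde may erode the facial selectivity, and the several Lewis-basic oxygens may slow the catalyst. Fallback from 21: EtMgBr (THF, −78 °C) gives the alcohol F4 as a C13 epimer mixture, drawn as the 13R isomer expected from chelation. Dess–Martin oxidation gives the ethyl ketone F5, and Zn(BH4)2 (Et2O, −20 °C) reduces it under chelation between the ring oxygen and the carbonyl, delivering hydride to the face that gives the anti (13S) alcohol, and the route is rejoined at 23.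

## Further compounds

F0 | step 4 | none | none
F1 | step 3 | trimethylsilyl enol ether of 4 (C6=C12; 9R,10S) | C[Si](C)(C)OC1=CC[C@@H]2OC(C)(C)O[C@@H]2CC1
F2 | step 5 | (3S,5R,6S,8R)-8-[(benzyloxy)methyl]-3-hydroxy-5,6-(isopropylidenedioxy)oxocan-2-one (7-epimer of 11) | O=C1[C@@H](O)C[C@H]2OC(C)(C)O[C@H]2C[C@H](COCc3ccccc3)O1
F3 | step 5 | (7R)-chloroacetate of 11 | O=C1[C@H](OC(=O)CCl)C[C@H]2OC(C)(C)O[C@H]2C[C@H](COCc3ccccc3)O1
F4 | step 13 | C13 epimer of 23 (13R, from chelation-controlled addition) | CC(C)[Si](C(C)C)(C(C)C)C#C/C=C\C[C@H]1O[C@@H]([C@@H](CC)O)C[C@@H]2OC(C)(C)O[C@@H]2C[C@H]1O[Si](C)(C)C(C)(C)C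
F5 | step 13 | C13 ethyl ketone | CC(C)[Si](C(C)C)(C(C)C)C#C/C=C\C[C@H]1O[C@@H](C(=O)CC)C[C@@H]2OC(C)(C)O[C@@H]2C[C@H]1O[Si](C)(C)C(C)(C)C
A1 | alternative 1 | aldol product: C6-allyl, C7-oxo, C9-hydroxy, C10-OTBS oxocane with C13 O-(4-methoxybenzyl) | C=CC[C@H]1O[C@@H]([C@H](CC)OCc2ccc(OC)cc2)C[C@H](O[Si](C)(C)C(C)(C)C)[C@H](O)CC1=O
A2 | alternative 1 | open-chain ether: C7 trimethylsilyl enol ether and C9 aldehyde | C=CC[C@@H](O[C@@H]([C@H](CC)OCc1ccc(OC)cc1)C[C@H](O[Si](C)(C)C(C)(C)C)C=O)C(=C)O[Si](C)(C)C
A3 | alternative 2 | C9/C10 acetonide of the target (identical with 25) | C#C/C=C\C[C@H]1O[C@@H]([C@H](CC)OC(C)=O)C[C@@H]2OC(C)(C)O[C@@H]2C[C@H]1OC(C)=O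
A4 | alternative 2 | cis-2,7-disubstituted oxepane with chloromethanesulfonate on exocyclic C6 | C#C/C=C\C[C@H](OS(=O)(=O)CCl)[C@H]1O[C@@H]([C@H](CC)OC(C)=O)C[C@@H]2OC(C)(C)O[C@@H]2C1
A5 | alternative 3 | (Z)-8-[(S)-1-(tert-butyldimethylsilyloxy)propyl]-3,4,7,8-tetrahydro-2H-oxocin-2-one (12R) | O=C1CC/C=C\C[C@H]([C@H](CC)O[Si](C)(C)C(C)(C)C)O1
A6 | alternative 3 | 2-methylene-4-vinyl-1,3-dioxane ketene acetal (4,6-cis isomer drawn) | C=C1O[C@H](C=C)C[C@H]([C@H](CC)O[Si](C)(C)C(C)(C)C)O1
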